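The synthesis opens the pyran ring of the cyclopenta[c]pyran core at C1–C7a and O2–C3. Once the C3=C4 enol ether alkene is moved to C4=C4a, ring atoms C1, O2, C3, C4, C4a and C7a map onto two partners. One is an aldehyde carbonyl (C1=O2, carried by coumarin C3'). The other is a 1-alkenylcyclopentene diene (C7a=C4a–C4=C3). A single Lewis acid catalysed oxo-Diels–Alder reaction thus unites both halves, closes the pyran and sets C1, C3 and C7a under the influence of the C7 methyl centre. Its precursors are 4-methoxy-5-methyl-3-formylcoumarin and an (S)-3-methylcyclopentenyl E-dienyne, whose silylated tertiary propargylic alcohol masks the senecioyl ketone.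

Key step: step 9

Numbering: unprimed locants follow cyclopenta[c]pyran (C1 coumarin-bearing, O2, C3, C4, C4a, C5–C7, C7a); primed locants belong to the coumarin.

Assumption: (S)-p-tol-BINAP is taken as the ligand antipode that gives the S centre in step 1. The sense is checked on a hydrolysed aliquot against commercial (R)-(+)-3-methylcyclopentanone, and the equally available (R)-ligand is used if it proves opposite.

Step 1
Reactants: 1 3-methylcyclopent-2-en-1-one
Product: 4 (3S)-3-methylcyclopent-1-en-1-yl trifluoromethanesulfonate, via bis-enoxysilane 2 (not isolated), via lithium enolate 3 (not isolated)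
Conditions: CuCl, NaOt-Bu, (S)-p-tol-BINAP (5 mol % each), Ph2SiH2 (0.55 equiv), toluene, 0 °C; MeLi (1.1 equiv), THF, 0 °C; Comins' reagent (1.1 equiv), −78 → 0 °C
Reagents that add atoms: Comins' reagent, N-(5-chloropyridin-2-yl)bis(trifluoromethanesulfonimide), O=S(=O)(N(c1ccc(Cl)cn1)S(=O)(=O)C(F)(F)F)C(F)(F)F
Why: Ligand-controlled copper hydride 1,4-hydrosilylation delivers hydride to one face of the β-carbon and sets the S methyl-bearing centre (future C7), the enol silane holds the double bond on the side of that centre, and Si-to-Li exchange followed by O-sulfonylation carries this regiochemistry unchanged into the enol triflate.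

Step 2
Reactants: 4 (3S)-3-methylcyclopent-1-en-1-yl trifluoromethanesulfonate
Product: 6 (3S)-1-ethynyl-3-methylcyclopent-1-ene, via TMS-enyne 5 (not isolated)
Conditions: TMS-acetylene, PdCl2(PPh3)2 (3 mol %), CuI (5 mol %), Et3N, THF, rt; then MeOH, K2CO3 (2 equiv), rt, under argon; 6 extracted into CH2Cl2, dried and carried on as a solution (volatile)
Reagents that add atoms: trimethylsilylacetylene, C#C[Si](C)(C)C
Why: Sonogashira coupling of an alkenyl triflate and carbonate-mediated methanolysis of the alkynyl C–Si bond are both routine, leave the ring alkene and the allylic stereocentre untouched, and telescoping avoids isolating two volatile hydrocarbons.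

Step 3
Reactants: 6 (3S)-1-ethynyl-3-methylcyclopent-1-ene
Product: 8 (3S)-1-[(1E)-1-iodoprop-1-en-2-yl]-3-methylcyclopent-1-ene, via alkenylalane 7 (not isolated)
Conditions: Me3Al (2.5 equiv), Cp2ZrCl2 (25 mol %), CH2Cl2, 0 °C → rt; then I2, THF, −30 → 0 °C
Reagents that add atoms: trimethylaluminium, C[Al](C)C; iodine, II
Why: Negishi zirconium-catalysed methylalumination adds CH3 and Al syn across the terminal alkyne of a conjugated enyne with Al at the terminus, and iodinolysis with retention gives the single E-iodide (iodine cis to the new methyl, trans to the ring), a geometry that carbonyl olefination of the corresponding methyl ketone would not secure.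

Step 4
Reactants: 9 2-methylbut-3-yn-2-ol
Product: 10 triethyl[(2-methylbut-3-yn-2-yl)oxy]silane
Conditions: TESCl, imidazole, DMAP (cat.), DMF, rt
Reagents that add atoms: chlorotriethylsilane, CC[Si](Cl)(CC)CC
Why: Routine silylation of a tertiary alcohol flanked by a slim alkyne; the TES group hides the Lewis basic, ionisable hydroxyl in steps 5 and 9 and is removable by fluoride.

Step 5
Reactants: 8 (3S)-1-[(1E)-1-iodoprop-1-en-2-yl]-3-methylcyclopent-1-ene; 10 triethyl[(2-methylbut-3-yn-2-yl)oxy]silane
Product: 11 triethyl({(5E)-2-methyl-6-[(3S)-3-methylcyclopent-1-en-1-yl]hept-5-en-3-yn-2-yl}oxy)silane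
Conditions: PdCl2(PPh3)2 (3 mol %), CuI (5 mol %), Et3N, THF, rt
Reagents that add atoms: none
Why: Sonogashira coupling of an alkenyl iodide runs at room temperature with retention of alkene geometry, so the E-dienyne is obtained stereodefined.

Step 6
Reactants: 12 1-(2-hydroxy-6-methylphenyl)ethan-1-one
Product: 13 4-hydroxy-5-methyl-2H-chromen-2-one
Conditions: NaH (3.5 equiv), (EtO)2CO, toluene, 110 °C; then aq. HCl
Reagents that add atoms: diethyl carbonate, CCOC(=O)OCC
Why: Claisen-type C-ethoxycarbonylation of the ketone enolate followed by lactonisation onto the phenoxide is the standard construction of 4-hydroxycoumarins from 2-hydroxyacetophenones.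

Step 7
Reactants: 13 4-hydroxy-5-methyl-2H-chromen-2-one
Product: 14 4-chloro-5-methyl-2-oxo-2H-chromene-3-carbaldehyde
Conditions: POCl3 (3 equiv), DMF, 0 → 60 °C; then ice-water
Reagents that add atoms: N,N-dimethylformamide, CN(C)C=O; phosphoryl chloride, O=P(Cl)(Cl)Cl; water, O
Why: The Vilsmeier–Haack reaction of 4-hydroxycoumarins formylates the nucleophilic C3' and at the same time converts the vinylogous acid OH into chloride, which is the established outcome for this heterocycle.

Step 8
Reactants: 14 4-chloro-5-methyl-2-oxo-2H-chromene-3-carbaldehyde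
Product: 15 4-methoxy-5-methyl-2-oxo-2H-chromene-3-carbaldehyde
Conditions: NaOMe (1.05 equiv), MeOH–THF, −20 → 0 °C; then aq. NH4Cl
Reagents that add atoms: sodium methoxide, C[O-].[Na+]
Why: The chloride sits at the β-position of a doubly activated alkene (a vinylogous acid chloride), so methoxide replaces it by addition–elimination faster than it opens the lactone, and any hemiacetal formed at the aldehyde reverts on work-up.

Step 9
Reactants: 11 triethyl({(5E)-2-methyl-6-[(3S)-3-methylcyclopent-1-en-1-yl]hept-5-en-3-yn-2-yl}oxy)silane; 15 4-methoxy-5-methyl-2-oxo-2H-chromene-3-carbaldehyde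
Product: 16 3-{(1R,3S,7S,7aR)-4,7-dimethyl-3-[3-methyl-3-(triethylsilyloxy)but-1-yn-1-yl]-1,3,5,6,7,7a-hexahydrocyclopenta[c]pyran-1-yl}-4-methoxy-5-methyl-2H-chromen-2-one
Conditions: Cu(OTf)2 (15 mol %), achiral 2,2'-(propane-2,2-diyl)bis(4,4-dimethyl-4,5-dihydrooxazole) (17 mol %), 2,6-di-tert-butyl-4-methylpyridine (20 mol %), 4 Å MS, CH2Cl2, −20 °C → rt; 11 in slight excess
Reagents that add atoms: none
Why: Cu(II) binds the formyl and lactone carbonyl oxygens of 15 in a six-membered chelate, which lowers the C=O LUMO and lets the aldehyde act as the 2π component towards the s-cis diene C7a=C4a–C4=C3 of 11 in a concerted but strongly asynchronous [4+2] cycloaddition, the closest known reaction type being the Lewis acid catalysed oxo-Diels–Alder reaction of chelating activated aldehydes such as glyoxylates with alkyl-substituted 1,3-dienes. The one ring closed, the 3,6-dihydro-2H-pyran, is the six-membered cycloadduct ring itself, with C1–C7a bonding leading and O2–C3 bonding following (in the stepwise limit a 6-endo capture of the allyl–propargyl cation by the copper alkoxide), so the pyran is annulated onto the existing cyclopentene. For regiochemistry, the conjugating alkynyl group at C3 puts the larger HOMO coefficient on the remote terminus C7a and stabilises developing positive charge at C3, so the electrophilic carbonyl carbon bonds to C7a and oxygen to C3. C7a is set by approach of the aldehyde to the cyclopentene face opposite the adjacent C7 methyl group, C3 follows from suprafacial addition to the E-alkene (H-3 and H-7a are both inside hydrogens and end up cis), and C1 follows from an exo coumarin, because chelation holds the metal and its ligand on the coumarin side of the carbonyl and this bulky unit avoids the C4 methyl and C5 methylene above the diene. The step needs chemoselectivity for C=O over the coumarin C3'=C4' alkene and over the O=CH–C3'=C4' oxadiene, which the fully substituted C4' (methoxy buttressed by the peri C5' methyl) secures, while the same crowding twists the methoxy group out of conjugation so that it weakens the aldehyde only slightly. The alkyne keeps the diene electron-rich where a C3 ketone would not, and the silyl ether, sieves and hindered pyridine suppress protic ionisation of the tertiary propargylic C–O bond and of the C3–O2 bond of the product.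

Step 10
Reactants: 16 3-{(1R,3S,7S,7aR)-4,7-dimethyl-3-[3-methyl-3-(triethylsilyloxy)but-1-yn-1-yl]-1,3,5,6,7,7a-hexahydrocyclopenta[c]pyran-1-yl}-4-methoxy-5-methyl-2H-chromen-2-one
Product: 17 3-[(1R,3S,7S,7aR)-3-(3-hydroxy-3-methylbut-1-yn-1-yl)-4,7-dimethyl-1,3,5,6,7,7a-hexahydrocyclopenta[c]pyran-1-yl]-4-methoxy-5-methyl-2H-chromen-2-one
Conditions: HF·pyridine, excess pyridine, THF, 0 °C
Reagents that add atoms: none
Why: Fluoride-driven Si–O cleavage under pyridine buffering frees the tertiary alcohol without acid strong enough to ionise the allylic and propargylic C3–O2 bond and without base able to attack the methoxycoumarin.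

Step 11
Reactants: 17 3-[(1R,3S,7S,7aR)-3-(3-hydroxy-3-methylbut-1-yn-1-yl)-4,7-dimethyl-1,3,5,6,7,7a-hexahydrocyclopenta[c]pyran-1-yl]-4-methoxy-5-methyl-2H-chromen-2-one
Product: 19 3-[(1R,4aS,7S,7aR)-4,7-dimethyl-3-(3-methylbut-2-enoyl)-1,4a,5,6,7,7a-hexahydrocyclopenta[c]pyran-1-yl]-4-methoxy-5-methyl-2H-chromen-2-one, via deconjugated ketone 18 (not isolated)
Conditions: MoO2(acac)2, Ph3PAuCl, AgOTf (3 mol % each), toluene, rt; then DBU (0.5 equiv), rt → 40 °C
Reagents that add atoms: none
Why: A Meyer–Schuster rearrangement through the molybdate ester of the only free hydroxyl, assisted by gold π-activation, shifts oxygen 1,3 onto the alkyne carbon next to C3 and gives senecioyl ketone 18, whose C3–H (α to the ketone, α to O2, allylic) is then removed by DBU so that the dienolate is reprotonated at C4a under equilibrating conditions, erasing C3 and giving the conjugated C3=C4 enol ether with H-4a on the face of H-7a, the less strained cis ring fusion.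

Step 12
Reactants: 19 3-[(1R,4aS,7S,7aR)-4,7-dimethyl-3-(3-methylbut-2-enoyl)-1,4a,5,6,7,7a-hexahydrocyclopenta[c]pyran-1-yl]-4-methoxy-5-methyl-2H-chromen-2-one
Product: 20 3-[(1R,4aS,7S,7aR)-4,7-dimethyl-3-(3-methylbut-2-enoyl)-1,4a,5,6,7,7a-hexahydrocyclopenta[c]pyran-1-yl]-4-hydroxy-5-methyl-2H-chromen-2-one (CNP0297827.1)
Conditions: LiCl (10 equiv), DMSO, 60 °C; then cold 0.5 M HCl
Reagents that add atoms: none
Why: The 4'-methoxy group is a vinylogous methyl carbonate twisted by its C3' and C5' neighbours, so chloride removes the methyl by SN2 dealkylation (as with methyl tetronates) under neutral conditions that spare the enone, the acyl enol ether and all four stereocentres; C1 already holds the more stable arrangement (coumarin trans to C7), so reversible oxa-Michael opening of the freed hydroxycoumarin should not erode it.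

Compound list
1 | 3-methylcyclopent-2-en-1-one | CC1=CC(=O)CC1 | starting material
2 | bis{[(3S)-3-methylcyclopent-1-en-1-yl]oxy}diphenylsilane | C[C@H]1CCC(O[Si](c2ccccc2)(c2ccccc2)OC2=C[C@@H](C)CC2)=C1 | intermediate
3 | lithium (3S)-3-methylcyclopent-1-en-1-olate | [Li]OC1=C[C@@H](C)CC1 | intermediate
4 | (3S)-3-methylcyclopent-1-en-1-yl trifluoromethanesulfonate | O=S(=O)(OC1=C[C@@H](C)CC1)C(F)(F)F | intermediate
5 | trimethyl{[(3S)-3-methylcyclopent-1-en-1-yl]ethynyl}silane | C[Si](C)(C)C#CC1=C[C@@H](C)CC1 | intermediate
6 | (3S)-1-ethynyl-3-methylcyclopent-1-ene | C#CC1=C[C@@H](C)CC1 | intermediate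
7 | dimethyl{(1E)-2-[(3S)-3-methylcyclopent-1-en-1-yl]prop-1-en-1-yl}alane | C[Al](C)/C=C(\C)C1=C[C@@H](C)CC1 | intermediate
8 | (3S)-1-[(1E)-1-iodoprop-1-en-2-yl]-3-methylcyclopent-1-ene | I/C=C(\C)C1=C[C@@H](C)CC1 | intermediate
9 | 2-methylbut-3-yn-2-ol | CC(C)(O)C#C | starting material
10 | triethyl[(2-methylbut-3-yn-2-yl)oxy]silane | C#CC(C)(C)O[Si](CC)(CC)CC | intermediate
11 | triethyl({(5E)-2-methyl-6-[(3S)-3-methylcyclopent-1-en-1-yl]hept-5-en-3-yn-2-yl}oxy)silane | CC(C)(O[Si](CC)(CC)CC)C#C/C=C(\C)C1=C[C@@H](C)CC1 | intermediate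
12 | 1-(2-hydroxy-6-methylphenyl)ethan-1-one | CC(=O)c1c(C)cccc1O | starting material
13 | 4-hydroxy-5-methyl-2H-chromen-2-one | Cc1cccc2oc(=O)cc(O)c12 | intermediate
14 | 4-chloro-5-methyl-2-oxo-2H-chromene-3-carbaldehyde | O=Cc1c(Cl)c2c(C)cccc2oc1=O | intermediate
15 | 4-methoxy-5-methyl-2-oxo-2H-chromene-3-carbaldehyde | O=Cc1c(OC)c2c(C)cccc2oc1=O | intermediate
16 | (1R,3S,7S,7aR) cycloadduct: C4=C4a alkene, C3 silyloxyalkynyl, C1 4-methoxy-5-methylcoumarin-3-yl; H-3 and H-7a cis, H-1 trans to H-7a, C7 methyl cis to H-7a | CC(C)(O[Si](CC)(CC)CC)C#C[C@H]1C(C)=C2CC[C@H](C)[C@H]2[C@H](c2c(OC)c3c(C)cccc3oc2=O)O1 | intermediate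
17 | (1R,3S,7S,7aR) tertiary propargylic alcohol derived from 16 | CC(C)(O)C#C[C@H]1C(C)=C2CC[C@H](C)[C@H]2[C@H](c2c(OC)c3c(C)cccc3oc2=O)O1 | intermediate
18 | (1R,3R,7S,7aR) C3 senecioyl ketone with the C4=C4a alkene | CC(C)=CC(=O)[C@H]1C(C)=C2CC[C@H](C)[C@H]2[C@H](c2c(OC)c3c(C)cccc3oc2=O)O1 | intermediate
19 | (1R,4aS,7S,7aR) cis-fused C3=C4 acyl enol ether, 4'-O-methyl ether of the target | CC(C)=CC(=O)C1=C(C)[C@H]2CC[C@H](C)[C@H]2[C@H](c2c(OC)c3c(C)cccc3oc2=O)O1 | intermediate
20 | CNP0297827.1, 3-[(1R,4aS,7S,7aR)-4,7-dimethyl-3-(3-methylbut-2-enoyl)-1,4a,5,6,7,7a-hexahydrocyclopenta[c]pyran-1-yl]-4-hydroxy-5-methyl-2H-chromen-2-one | CC(C)=CC(=O)C1=C(C)[C@H]2CC[C@H](C)[C@H]2[C@H](c2c(O)c3c(C)cccc3oc2=O)O1 | target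

Total step count: 12
Longest linear sequence: 8 steps (1, 2, 3, 5, 9, 10, 11, 12)

Steps most likely to fail

Step 9.
- **What may go wrong:** The cross-conjugated formyl group may react too slowly. Cycloaddition could then be overtaken by carbonyl-ene hydrogen transfer from the C4 methyl or C5 methylene, by bonding in the reversed orientation, or by Lewis acid ionisation of the propargylic silyl ether. Incomplete exo selectivity alone is tolerable, because C1 becomes epimerisable by reversible oxa-Michael opening once the hydroxycoumarin is free.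
- **Fallback (from 11 and 13, back at 16):** Ring construction and coumarin attachment are separated. Diene 11 is cycloadded under the same copper catalysis to ethyl glyoxylate, the archetypal chelating heterodienophile, to give the C1 ethyl ester F1 (either C1 epimer serves). LiOH hydrolysis gives the carboxylic acid F2. Oxidative decarboxylation with Pb(OAc)4 gives the C1 acetoxy acetal F3. BF3·OEt2 at −78 °C ionises this to the cyclic oxocarbenium ion, which C-alkylates hydroxycoumarin 13 at C3' from the face opposite C7 to give the 4'-hydroxy cycloadduct analogue F4. O-methylation with TMSCHN2 returns to 16.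

Step 11.
- **What may go wrong:** The carbophilic acid may trigger loss of the doubly activated C3–O2 bond or engage the skipped enyne. Reprotonation of the dienolate may also stall at C3 or deliver the trans ring fusion.
- **Fallback (from 17, back at 19):** π-Acid catalysis is avoided. [Cp*Ru(MeCN)3]PF6-catalysed trans-hydrosilylation with (EtO)3SiH places silicon on the alkyne carbon remote from the carbinol and gives the Z-vinylsilane F5. Tamao–Fleming oxidation (KF, KHCO3, H2O2) gives the β-hydroxy ketone F6. Dehydration with Burgess reagent, then DBU in the same flask, leads by way of 18 to 19.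

Step 12.
- **What may go wrong:** Heating the acyl enol ether with halide, and the liberation of the hydroxycoumarin anion next to a good enolate leaving group, may cause ring opening that does not reclose cleanly, or addition to the enone.
- **Fallback (from 17, back at 20):** The methyl group is removed before the sensitive chromophore exists. LiCl in DMSO converts 17 into the hydroxycoumarin alkynol F7. The Mo/Au/Ag Meyer–Schuster conditions give the hydroxycoumarin deconjugated ketone F8 (not isolated). DBU (2 equiv) then moves the alkene, sets C4a and lets C1 settle at its more stable configuration, giving 20 after mild acidification.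

Further compounds
F1 | step 9 | ethyl (3S,7S,7aR)-4,7-dimethyl-3-[3-methyl-3-(triethylsilyloxy)but-1-yn-1-yl]-1,3,5,6,7,7a-hexahydrocyclopenta[c]pyran-1-carboxylate (C1 epimers both usable) | CC(C)(O[Si](CC)(CC)CC)C#C[C@H]1C(C)=C2CC[C@H](C)[C@H]2C(C(=O)OCC)O1
F2 | step 9 | corresponding C1 carboxylic acid | CC(C)(O[Si](CC)(CC)CC)C#C[C@H]1C(C)=C2CC[C@H](C)[C@H]2C(C(=O)O)O1
F3 | step 9 | corresponding C1 acetoxy acetal | CC(C)(O[Si](CC)(CC)CC)C#C[C@H]1C(C)=C2CC[C@H](C)[C@H]2C(OC(C)=O)O1
F4 | step 9 | 4'-hydroxy analogue of 16, (1R,3S,7S,7aR) | CC(C)(O[Si](CC)(CC)CC)C#C[C@H]1C(C)=C2CC[C@H](C)[C@H]2[C@H](c2c(O)c3c(C)cccc3oc2=O)O1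
F5 | step 11 | Z-vinylsilane from trans addition of H and Si(OEt)3 to the alkyne of 17, silicon on the carbon attached to C3 | CC(C)(O)/C=C(\[Si](OCC)(OCC)OCC)[C@H]1C(C)=C2CC[C@H](C)[C@H]2[C@H](c2c(OC)c3c(C)cccc3oc2=O)O1
F6 | step 11 | C3 (3-hydroxy-3-methylbutanoyl) ketone | CC(C)(O)CC(=O)[C@H]1C(C)=C2CC[C@H](C)[C@H]2[C@H](c2c(OC)c3c(C)cccc3oc2=O)O1
F7 | step 12 | 4'-hydroxy analogue of 17 | CC(C)(O)C#C[C@H]1C(C)=C2CC[C@H](C)[C@H]2[C@H](c2c(O)c3c(C)cccc3oc2=O)O1
F8 | step 12 | 4'-hydroxy analogue of 18 | CC(C)=CC(=O)[C@H]1C(C)=C2CC[C@H](C)[C@H]2[C@H](c2c(O)c3c(C)cccc3oc2=O)O1
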